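The runs stem from a simulated flask for substances that don't exist.

**The initiator's fork.** The initiator molecule is the one I follow in this flask: it either begins a chain or is lost without one.

all flasks: initiator 0.85 mM

|  | free monomer | remark | time |
|---|---|---|---|
| cedar | 17 mM | run made earlier |  |
| alder | 26 mM | run made earlier |  |
| flask | 34 mM |  | 12 h |

| run | time / h | monomer in chains / % | free monomer / % |
|---|---|---|---|
| cedar | 1.00 | 19 | 83 |
| cedar | 3.00 | 46 | 57 |
| cedar | 6.00 | 56 | 43 |
| cedar | 8.00 | 60 | 40 |
| cedar | 12.0 | 63 | 35 |
| alder | 2.50 | 41 | 57 |
| alder | 5.00 | 57 | 33 |
| alder | 8.00 | 72 | 29 |
| alder | 10.0 | 73 | 24 |
| alder | 12.0 | 80 | 23 |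

(readings scatter by 2 percentage points)

- the average divides the monomer in chains by the number of chains begun, living and dead together
- the numbers in the tables scatter with a standard deviation of 2 percentage points
- the earlier runs do not show the number of chains; that part of a forecast is a guess

1. whether the average number of monomer units in a chain (chains begun, living or dead) reaches 100 by 12 h (no / yes)
2. average number of monomer units in a chain (chains begun, living or dead) at 12 h

**Charge ratio.** The flask's charges, c(free monomer)/c(initiator), give 40.0; I call this the charge ratio, the target degree of polymerisation. The average length is the charge ratio times the share of free monomer in chains, divided by the chance that an initiator begins a chain.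

**Question reversed.** To reach 100, what must hold? Taking alder's reading of 80% in chains at 12.0 h as the flask's share, the chance in the flask would have to be 32.0%, and with a full share it would have to be 40.0%. The readings do not show the number of chains, so that chance is a guess, but cedar already reads 19% in chains at 1.00 h, with no visible lag. I take the chance as one and commit to no, with about 32.0.

**The forecast.** It says no and 36, within 28 to 65, above my figure. It calls the needed loss of initiator a thing “which is unlikely given the fast start”.

**The result.** The flask gives no, with an average length of 34.0.

    free monomer + living end → monomer in chains + living end, rate k1*[living end]*[free monomer] (k = 0.116 M⁻¹ s⁻¹)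
    monomer in chains + living end → free monomer + living end, rate k2*[living end] as long as [monomer in chains] is above zero (k = 6.58 × 10⁻⁴ s⁻¹)
    free monomer + initiator → living end + monomer in chains (k = 0.0435 M⁻¹ s⁻¹)
    2 initiator → spent initiator (k = 0.0678 M⁻¹ s⁻¹)

**Ratio reused.** At 12.0 h the flask has 81.9% in chains, so the charge ratio with a chance of one gives 32.8, against the 34.0 found. In the flask the consumption of initiator is the largest single effect on this length: the same run without that consumption gives 2.33, against 34.0. The neighbour flask charged with 85 mM of free monomer has a charge ratio of 100 and 91.9% in chains, which reckons to 91.9, and it reaches 93.3.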